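Readings and results come from a simulation from invented constants; noise was put on by code.

Product in these flasks comes through the catalyst, and this holds from start to end. So I count turnovers: product over free catalyst charged (the turnover number).

| flask | starting material | free catalyst | time |
|---|---|---|---|
| winter | 0.600 M | 0.00600 M |  |
| summer | 0.240 M | 0.00600 M |  |
| dusk | 0.600 M | 0.00300 M |  |
| autumn | 0.300 M | 0.00600 M |  |
| dawn | 0.600 M | 0.00170 M | 7.5 min |

| winter run: time / min | winter run: [product] / M | summer run: time / min | summer run: [product] / M | dusk run: time / min | dusk run: [product] / M | autumn run: time / min | autumn run: [product] / M |
|---|---|---|---|---|---|---|---|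
| 1.5 | 0.0904 | 1.5 | 0.0497 | 1.5 | 0.0456 | 1.5 | 0.0525 |
| 3.0 | 0.1251 | 3.0 | 0.0653 | 3.0 | 0.0640 | 3.0 | 0.0799 |
| 4.5 | 0.1440 | 4.5 | 0.0803 | 4.5 | 0.0744 | 4.5 | 0.0854 |
| 6.0 | 0.1528 | 6.0 | 0.0830 | 6.0 | 0.0790 | 6.0 | 0.0913 |
| 7.5 | 0.1571 | 7.5 | 0.0827 | 7.5 | 0.0853 | 7.5 | 0.0997 |

(each reading ± 0.002 M)

- Overall: starting material -> product, with free catalyst as catalyst.
- Constant volume, constant temperature.
- Readings of a species count what is bound in complexes too.
- An order is taken over about fifteen percent of the charge, up and down.

- apparent order in [starting material] of the starting rate, round the charge of the winter run (the rate where two percent of its starting material have turned into product) (one fixed amount of product, the same in the runs compared)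
- apparent order in [free catalyst] of the starting rate, round the charge of the winter run (the rate where two percent of its starting material have turned into product)
- product in the dawn run at 7.5 min, as a share of the starting material charged

1. First instants. At 1.5 min the winter run reads 15.1 turnovers and the dusk run 15.2. Catalyst differs between them, yet the count barely moves. These two readings give an order in catalyst of 0.987. The autumn run, with the winter catalyst and half the winter charge of starting material, reads 8.75. Over that wide span I read an order in starting material of 0.784.

2. The middle. In the next interval the winter run gains 5.78 turnovers. That gain is 0.384 of the first interval's, less than the 0.791 of its charge that starting material keeps at 3.0 min. So I read the working catalyst in the winter run as fading.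

3. The end. From 6.0 min to 7.5 min the winter run gains 0.717 turnovers, with 0.443 M of starting material left. So the winter run is slowing with that starting material still in hand. The dusk run at 7.5 min reads 28.4 turnovers: that is my final turnover count, product at the last reading over free catalyst charged. The winter run reads 26.2, a little less, with twice the catalyst.

4. The dawn run. It has the charge of the dusk run and less catalyst, so I carry the dusk count over. That gives 0.0483 M of product, or 8.06% of the charge. The scatter of one reading is 0.667 turnovers on that count, which is 0.189% of the dawn charge.

The forecast gives 0.58 for the order in starting material, 1.05 for the order in free catalyst and 7.9% for the dawn share, on the grounds that “the catalyst dies”, and it stands below my order in starting material and below my share.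

The flask gives 0.68 for the order in starting material, 1.1 for the order in free catalyst and 7.89% for the dawn share.

    free catalyst + starting material → product + free catalyst (60.00 M⁻¹ min⁻¹)
    free catalyst → spent catalyst (0.4878 min⁻¹)
    2 starting material ⇌ idle substrate dimer, settled at all times (3.180 M⁻¹)

In the dawn run free catalyst made product from starting material while it fell with a half-life of 1.42 min; by 7.5 min it stood at 4.38 × 10⁻⁵ M of its 0.00170 M, the rest being spent catalyst, and product stood at 0.0474 M, or 27.9 turnovers against the 28.4 I carried. In the winter run a quarter of the charge asks for 25.0 turnovers, close under that 28.4, and it came at 5.47 min, while the 12.5 of the autumn run came at 2.71 min.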